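## Structural features

The target is a biflavonoid in which an upper 4′,7-dihydroxyflavan (benzo ring A, pyran ring C, aryl ring B) is bonded through its C-4 to C-6 of a lower epiafzelechin unit (benzo ring D, the lower pyran, aryl ring E). The upper pyran holds two stereocentres in a 1,3-relationship, C-2 (S) and C-4 (S), with both aryl groups cis. The lower pyran holds two adjacent stereocentres, C-2 (R) and C-3 (R), with aryl and hydroxyl cis; the aromatic ring D insulates the two pairs from each other. The fragile elements are six oxidisable phenols, two cyclic benzylic ethers (O-1 to C-2 in each half, both para to an oxygenated ring, so acid can ionise and epimerise them), the doubly benzylic interflavan carbon on a phloroglucinol-type ring, and the 2,3-cis alcohol, which is the less stable epimer. The real difficulty is threefold: attaching the upper unit at C-6 and not C-8 of ring D, controlling absolute configuration in each half without any relay between them, and reaching the cis arrangement at C-2/C-3. The key step uses the fact that O-1 sits on C-8a and C-4 on the neighbouring C-4a of ring D, the ortho-hydroxy/ortho-carbon pattern of a salicylaldehyde, while C-2 and C-3 are the β- and α-carbons of a 4-oxygenated cinnamaldehyde. A formyl group left on C-3 by such an annulation can afterwards be exchanged for the C-3 oxygen. Before the lower pyran exists, ring D has a twofold axis through the interflavan carbon and the para oxygen, so functionalisation ortho to that oxygen can only lead to the 4→6 isomer.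

## Logic of the disconnections

19 is traced to 18 by cutting the five O–CH2 bonds of benzyl ethers. Benzyl is chosen for every phenol so that one neutral hydrogenolysis uncovers the air-sensitive hexaol at the very end. The gain is that every earlier compound is non-phenolic, except where a single phenol is needed. The demand is that the cyclic benzylic C-2–O-1 bonds and the interflavan bond survive the hydrogenolysis.

18 is traced to 17 by removing the C-3–H bond (alcohol to ketone). The cis relationship can then be set by a bulky hydride entering anti to the C-2 aryl group. The gain is one stereocentre less in the lower pyran. The demand is that 17 does not enolise towards C-2 before or during reduction.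

17 is traced through 16 to 15 by replacing the C-3–O bond with a C-3–CHO bond and a C-3=C-4 double bond. The reason is that a 3-formyl-2H-chromene is exactly what an enal-based annulation delivers. The gain is a condensation product in place of an α-aryl-α-alkoxy ketone. The demand is an oxidative carbon-to-oxygen exchange in which the alkenyl carbon migrates and the electron-rich rings are left alone.

15 is traced to 12 and 13 by cutting O-1–C-2 and C-3–C-4 of the lower pyran. Both bonds follow natural polarity (phenol oxygen onto an enal β-carbon, enamine α-carbon onto an aldehyde). The gain is the removal of the whole lower pyran, ring E and the last lower stereocentre in one step. The demand is catalyst-controlled facial selectivity at C-2, because the upper stereocentres are too far away to help.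

12 is traced to 10 by cutting the bond between ring D and the formyl carbon. Ortho-formylation of a phenol is regiospecific here because both ortho carbons of 10 are equivalent. The gain is a symmetric ring D and a guaranteed 4→6 pattern. The demand is clean mono-formylation next to a benzyloxy group.

10 is traced to 9 by cutting the O–Si bond. The silyl ether is the device that distinguishes the para oxygen of ring D from the two benzylated ones. The demand is fluoride cleavage without loss of benzyl ethers.

9 is traced through 8 to 5 and 7 by cutting O-1–C-2 and C-3–C-4 of the upper pyran (a retro-[4+2] of the chroman). The gain is the loss of both upper stereocentres and a split into a benzhydrol and a styrene. The demand is enantioface control on a hindered, strongly stabilised intermediate and cis selectivity.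

5 is traced through 4 to 2 and 3 by cutting the bond between the carbinol carbon (future C-4) and ring D. The carbon between the two benzyloxy groups of 2 is the natural site of lithiation, and 3 supplies ring A with its ortho-hydroxyl. The gain is two simple benzene derivatives. The demand is metalation on the ring and not at a benzylic CH2.

2 is traced to 1 by cutting the O–Si bond, and 7 and 13 are each traced to 6 by cutting a C=C bond (one-carbon and two-carbon Wittig extensions). Both arylpropanoid pieces therefore come from the same aldehyde. The demand is (E)-geometry in 13.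

## Other disconnections considered

Alternative 1: The cut runs through ring D itself, at C-5–C-6 and C-7–C-8 (with C-4a–C-5 opened and re-formed on the way). This divides the target into a pyran-fused 3-alkoxycyclobutenone A1 carrying the lower C-2 and C-3 stereocentres and an upper flavan A2 whose C-4 bears a silyloxyethynyl group. In the forward step, heating A1 with A2 should set off four-electron ring opening, [2+2] addition to the ynol ether, a second ring opening and six-electron closure, and give phenol A3 after tautomerisation.
- In favour: the interflavan position is written into the alkyne carbon, so the 4→6 outcome is as secure as in the chosen plan and does not depend on symmetry. All four stereocentres exist before the union, so the coupling is stereochemically silent; on this point the alternative is better than the chosen plan. No acid, base or oxidant is needed.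
- Against: A1 is a strained bicycle with a benzyloxy group β to the latent ketene carbonyl and has no short synthesis. A2 needs homologation of an upper flavan-4-carboxylate to an ynolate, and its C-4 hydrogen is benzylic and propargylic, hence epimerisable.
- Comparison: structurally it avoids the epimerisable ketone 17. Mechanistically a thermal pericyclic cascade needs no catalyst control and is more predictable than step 8. In step economy it is clearly worse, since each partner needs its own multi-step asymmetric synthesis, although the endgame from A3 (desilylation, hydrogenolysis) would be one step shorter than from 15.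

Alternative 2: The cut is through the upper pyran at C-3–C-4 and O-1–C-2, giving 5 and 7. In the forward step a chiral Brønsted acid ionises 5 to 8, which adds 7 and closes the pyran to A4; A4 is the same compound as 9.
- In favour: two bonds, one ring and both upper stereocentres arise from achiral, easily made pieces in one catalytic step, with inherent cis selectivity. It creates two stereocentres against one in step 8 and is in that respect the better step.
- Against, as the organising idea for the whole molecule: it says nothing about the lower unit. Ring D must either be elaborated afterwards or be brought in as a complete protected flavan-3-ol aryl group, which would make the benzhydrol much bulkier and expose the lower C-2 ether to the acid.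
- Comparison: the two plans are complements, not rivals. The chosen route uses this cycloaddition as step 4, so the step count is identical. It is ranked second only because the harder problems of this target (the 4→6 attachment and a cis alcohol remote from any controlling centre) lie in the lower pyran.

Alternative 3: The cut is at C-4–C-4a of the lower unit, leading back to the aryl ether epoxide A5, in which phenol 10 is etherified at the benzylic carbon of a 1-aryl-2,3-epoxypropyl unit. In the forward step a mild Lewis acid (the monovalent gold complex Ph3PAuNTf2, or BF3·OEt2) activates the epoxide and a ring D carbon ortho to the ether oxygen attacks the CH2 terminus (6-endo), giving A6; A6 is the same compound as 18.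
- In favour: both lower stereocentres are set by reagent control before ring closure and are not touched by it. The ketone 17 is avoided. Symmetry of ring D again makes the two ortho carbons equivalent, which is equal to the chosen plan. A6 is one step from the target against three from 15, so the alternative is better on the endgame.
- Against: the cis series needs the ether oxygen and the epoxide oxygen syn, which means a Mitsunobu inversion at a 4-benzyloxybenzylic carbinol, where ionisation can leak configuration. The same C–O bond can ionise under the Lewis acid, and 5-exo opening or hydride shift of the epoxide can compete.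
- Comparison: structurally it reaches the same penultimate compound. Mechanistically it exchanges covalent aminocatalysis for an SN2-like Friedel–Crafts alkylation. Overall step economy is equal or slightly better. It is kept as the fallback for the key step.

Key step: step 8

Remark: 1 and 3 are treated as catalogue compounds; the sense of induction of the chiral acid in step 4 cannot be predicted from a simple model, so the catalyst antipode is to be matched to the (2S,4S) product.

Abbreviation used in names: Fl = (2S,4S)-7-(benzyloxy)-2-[4-(benzyloxy)phenyl]chroman-4-yl.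

## Steps

Step 1
Reactants: 1 3,5-bis(benzyloxy)phenol
Product: 2 1,3-bis(benzyloxy)-5-(triisopropylsilyloxy)benzene
Conditions: TIPSCl, imidazole, DMF, rt
Reagents that add atoms: triisopropylsilyl chloride, CC(C)[Si](Cl)(C(C)C)C(C)C
Why: Standard O-silylation of an unhindered phenol; the bulky silyl ether marks the oxygen that must later be the only free phenol, resists n-BuLi and is a poor ortho-director, so it leaves the carbon between the two benzyloxy groups as the site of lithiation.

Step 2
Reactants: 2 1,3-bis(benzyloxy)-5-(triisopropylsilyloxy)benzene; 3 4-(benzyloxy)-2-hydroxybenzaldehyde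
Product: 5 (4-benzyloxy-2-hydroxyphenyl)[2,6-bis(benzyloxy)-4-(triisopropylsilyloxy)phenyl]methanol as the racemate, via aryllithium 4 (not isolated)
Conditions: 2 (2.2 equiv), n-BuLi (2.1 equiv), THF, 0 °C; then 3, −78 → 0 °C; H2O
Reagents that add atoms: none
Why: Directed ortho-metalation at the ring carbon flanked by two alkoxy groups, then 1,2-addition of the aryllithium to the aldehyde; the first equivalent of 4 deprotonates the phenol of 3 and returns 2. The carbinol centre is racemic and is erased in step 4; 5 is acid-labile and is to be handled on base-washed silica.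

Step 3
Reactants: 6 4-(benzyloxy)benzaldehyde
Product: 7 1-(benzyloxy)-4-vinylbenzene
Conditions: Ph3PCH3Br, KOtBu, THF, 0 °C → rt
Reagents that add atoms: methyltriphenylphosphonium bromide, C[P+](c1ccccc1)(c1ccccc1)c1ccccc1.[Br-]
Why: Wittig methylenation of a non-enolisable aryl aldehyde.

Step 4
Reactants: 5 (4-benzyloxy-2-hydroxyphenyl)[2,6-bis(benzyloxy)-4-(triisopropylsilyloxy)phenyl]methanol; 7 1-(benzyloxy)-4-vinylbenzene
Product: 9 (2S,4S)-7-(benzyloxy)-2-[4-(benzyloxy)phenyl]-4-[2,6-bis(benzyloxy)-4-(triisopropylsilyloxy)phenyl]chroman, via o-quinone methide 8 (not isolated)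
Conditions: 3,3′-bis(2,4,6-triisopropylphenyl)-BINOL N-triflylphosphoramide (5 mol%, the enantiomer that gives 9), 7 (1.5 equiv), 4 Å MS, toluene, −20 °C → rt
Reagents that add atoms: none
Why: The chiral Brønsted acid dehydrates 5 to the o-quinone methide, held as a hydrogen-bonded ion pair, and the styrene adds in an asynchronous inverse-demand [4+2] cycloaddition (C-4 to the CH2 terminus, then O-1 to the benzylic carbon), a known reaction type for o-hydroxybenzhydrols and styrenes. The catalyst fixes the face of the o-quinone methide (C-4), and the endo-like approach places both aryl groups cis (C-2), which is also the diequatorial, thermodynamically preferred arrangement.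

Step 5
Reactants: 9 (2S,4S)-7-(benzyloxy)-2-[4-(benzyloxy)phenyl]-4-[2,6-bis(benzyloxy)-4-(triisopropylsilyloxy)phenyl]chroman
Product: 10 3,5-bis(benzyloxy)-4-Fl-phenol
Conditions: Bu4NF, THF, 0 °C; H2O
Reagents that add atoms: none
Why: Fluoride cleaves the aryl silyl ether selectively; benzyl ethers and both stereocentres are not affected.

Step 6
Reactants: 10 3,5-bis(benzyloxy)-4-Fl-phenol
Product: 12 2,4-bis(benzyloxy)-3-Fl-6-hydroxybenzaldehyde, via salicyl alcohol 11 (not isolated)
Conditions: MgCl2, Et3N, (CH2O)n, MeCN, reflux; cold dilute aq. HCl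
Reagents that add atoms: paraformaldehyde (as formaldehyde), C=O
Why: Magnesium phenoxide-directed ortho-formylation (Casnati–Skattebøl): formaldehyde is delivered to the carbon ortho to the only free hydroxyl, and a second formaldehyde oxidises the hydroxymethyl intermediate by hydride transfer. The two ortho carbons are equivalent, so only one regioisomer can form and the later 4→6 linkage is fixed.

Step 7
Reactants: 6 4-(benzyloxy)benzaldehyde
Product: 13 (E)-3-[4-(benzyloxy)phenyl]prop-2-enal
Conditions: Ph3P=CHCHO, toluene, 80 °C
Reagents that add atoms: (triphenylphosphoranylidene)acetaldehyde, O=CC=P(c1ccccc1)(c1ccccc1)c1ccccc1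
Why: Wittig two-carbon homologation with a stabilised ylide, which gives the (E)-enal; a slight deficit of ylide limits further homologation of the product.

Step 8
Reactants: 12 2,4-bis(benzyloxy)-3-Fl-6-hydroxybenzaldehyde; 13 (E)-3-[4-(benzyloxy)phenyl]prop-2-enal
Product: 15 (2R)-5,7-bis(benzyloxy)-2-[4-(benzyloxy)phenyl]-6-Fl-2H-chromene-3-carbaldehyde, via aldol adduct 14 (not isolated)
Conditions: (S)-2-[diphenyl(trimethylsilyloxy)methyl]pyrrolidine (20 mol%), 2-nitrobenzoic acid (20 mol%), 13 (1.5 equiv), 4 Å MS, toluene, 0 °C → rt
Reagents that add atoms: none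
Why: The secondary amine condenses with 13 to an (E)-iminium ion; the acid co-catalyst helps the hydrogen-bonded phenol of 12 to add to its β-carbon (O-1 to C-2), the resulting enamine adds through its α-carbon to the neighbouring formyl group (C-3 to C-4), and dehydration of aldol 14 with hydrolysis releases 15 and the catalyst. The closest known reaction type is the diarylprolinol silyl ether-catalysed domino oxa-Michael/aldol condensation of salicylaldehydes with cinnamaldehydes to 2-aryl-2H-chromene-3-carbaldehydes. The lower pyran is closed in the aldol event, a 6-(enolexo)-exo-trig cyclisation that follows an intermolecular conjugate addition. The only new stereocentre, C-2, is under catalyst control: the CPh2OSiMe3 group of the (S)-pyrrolidine shields one face of the s-trans iminium ion, so the phenol should enter from the open face, which corresponds to 2R; the upper stereocentres are too remote to interfere, and the (R)-catalyst would be used if the sense proved opposite. Chemoselectivity is secured by the substrate, since the hydroxyl ortho to the formyl group is the only free phenol, and regiochemistry by the fixed ortho relationship of OH and CHO. Reversal of the oxa-Michael step, the main threat to C-2, is countered by the fast intramolecular aldol/dehydration, by molecular sieves, and by working at or below room temperature and stopping once 12 is consumed. Both partners are electron-rich, so an excess of 13 and the acid co-catalyst are used to keep the rate acceptable.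

Step 9
Reactants: 15 (2R)-5,7-bis(benzyloxy)-2-[4-(benzyloxy)phenyl]-6-Fl-2H-chromene-3-carbaldehyde
Product: 17 (2R)-5,7-bis(benzyloxy)-2-[4-(benzyloxy)phenyl]-6-Fl-chroman-3-one, via enol formate 16 (not isolated)
Conditions: mCPBA (1.1 equiv), Na2HPO4, CH2Cl2, 0 °C; aq. Na2S2O3 wash; crude in THF/MeOH, KHCO3, 0 °C
Reagents that add atoms: 3-chloroperbenzoic acid, O=C(OO)c1cccc(Cl)c1
Why: Baeyer–Villiger oxidation of the enal: the electron-rich alkenyl carbon C-3, conjugated with ring D, migrates in the Criegee adduct in preference to hydride (as the aryl group does in a Dakin oxidation) and gives the enol formate. Mild methanolysis frees the enol, which ketonises by protonation at C-4; C-2 is not involved in either event, and weak base at 0 °C for a short time is meant to keep the now enolisable C-2 intact.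

Step 10
Reactants: 17 (2R)-5,7-bis(benzyloxy)-2-[4-(benzyloxy)phenyl]-6-Fl-chroman-3-one
Product: 18 (2R,3R)-5,7-bis(benzyloxy)-2-[4-(benzyloxy)phenyl]-6-Fl-chroman-3-ol
Conditions: LiBH(s-Bu)3, THF, −78 °C; H2O
Reagents that add atoms: none
Why: The bulky trialkylborohydride attacks the ketone from the face anti to the C-2 aryl group and gives the 2,3-cis alcohol (3R), the known outcome for benzylated 2-arylchroman-3-ones; the low temperature disfavours enolisation towards C-2.

Step 11
Reactants: 18 (2R,3R)-5,7-bis(benzyloxy)-2-[4-(benzyloxy)phenyl]-6-Fl-chroman-3-ol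
Product: 19 (2R,3R)-2-(4-hydroxyphenyl)-6-[(2S,4S)-7-hydroxy-2-(4-hydroxyphenyl)chroman-4-yl]chroman-3,5,7-triol
Conditions: H2 (1 atm), Pd(OH)2/C, THF/MeOH, rt
Reagents that add atoms: none
Why: Hydrogenolysis of the five benzyl ethers under neutral conditions; the cyclic benzylic C-2–O-1 bonds of flavans are known to persist if the reaction is stopped at complete debenzylation, and no stereocentre is touched.

## Compound list

1 | 3,5-bis(benzyloxy)phenol | Oc1cc(OCc2ccccc2)cc(OCc2ccccc2)c1 | starting material
2 | 1,3-bis(benzyloxy)-5-(triisopropylsilyloxy)benzene | CC(C)[Si](Oc1cc(OCc2ccccc2)cc(OCc2ccccc2)c1)(C(C)C)C(C)C | intermediate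
3 | 4-(benzyloxy)-2-hydroxybenzaldehyde | O=Cc1ccc(OCc2ccccc2)cc1O | starting material
4 | [2,6-bis(benzyloxy)-4-(triisopropylsilyloxy)phenyl]lithium | [Li]c1c(OCc2ccccc2)cc(O[Si](C(C)C)(C(C)C)C(C)C)cc1OCc1ccccc1 | intermediate (not isolated)
5 | (4-benzyloxy-2-hydroxyphenyl)[2,6-bis(benzyloxy)-4-(triisopropylsilyloxy)phenyl]methanol, racemic | OC(c1ccc(OCc2ccccc2)cc1O)c1c(OCc2ccccc2)cc(O[Si](C(C)C)(C(C)C)C(C)C)cc1OCc1ccccc1 | intermediate
6 | 4-(benzyloxy)benzaldehyde | O=Cc1ccc(OCc2ccccc2)cc1 | starting material
7 | 1-(benzyloxy)-4-vinylbenzene | C=Cc1ccc(OCc2ccccc2)cc1 | intermediate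
8 | 3-(benzyloxy)-6-{[2,6-bis(benzyloxy)-4-(triisopropylsilyloxy)phenyl]methylidene}cyclohexa-2,4-dien-1-one (o-quinone methide) | O=C1C=C(OCc2ccccc2)C=CC1=Cc1c(OCc2ccccc2)cc(O[Si](C(C)C)(C(C)C)C(C)C)cc1OCc1ccccc1 | intermediate (not isolated)
9 | (2S,4S)-7-(benzyloxy)-2-[4-(benzyloxy)phenyl]-4-[2,6-bis(benzyloxy)-4-(triisopropylsilyloxy)phenyl]chroman (2,4-cis) | c1ccccc1COc1ccc([C@@H]2C[C@H](c3c(OCc4ccccc4)cc(O[Si](C(C)C)(C(C)C)C(C)C)cc3OCc3ccccc3)c3ccc(OCc4ccccc4)cc3O2)cc1 | intermediate
10 | 3,5-bis(benzyloxy)-4-Fl-phenol | c1ccccc1COc1ccc([C@@H]2C[C@H](c3c(OCc4ccccc4)cc(O)cc3OCc3ccccc3)c3ccc(OCc4ccccc4)cc3O2)cc1 | intermediate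
11 | 3,5-bis(benzyloxy)-4-Fl-2-(hydroxymethyl)phenol, formed as its magnesium salt | c1ccccc1COc1ccc([C@@H]2C[C@H](c3c(OCc4ccccc4)cc(O)c(CO)c3OCc3ccccc3)c3ccc(OCc4ccccc4)cc3O2)cc1 | intermediate (not isolated)
12 | 2,4-bis(benzyloxy)-3-Fl-6-hydroxybenzaldehyde | c1ccccc1COc1ccc([C@@H]2C[C@H](c3c(OCc4ccccc4)cc(O)c(C=O)c3OCc3ccccc3)c3ccc(OCc4ccccc4)cc3O2)cc1 | intermediate
13 | (E)-3-[4-(benzyloxy)phenyl]prop-2-enal | O=C/C=C/c1ccc(OCc2ccccc2)cc1 | intermediate
14 | 5,7-bis(benzyloxy)-2-[4-(benzyloxy)phenyl]-6-Fl-4-hydroxychroman-3-carbaldehyde; C-2 arranged in space as in 15 (formally 2S here because the priorities change), C-3 and C-4 undefined and lost on dehydration | c1ccccc1COc1ccc([C@@H]2C[C@H](c3c(OCc4ccccc4)cc4c(c3OCc3ccccc3)C(O)C(C=O)[C@@H](c3ccc(OCc5ccccc5)cc3)O4)c3ccc(OCc4ccccc4)cc3O2)cc1 | intermediate (not isolated)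
15 | (2R)-5,7-bis(benzyloxy)-2-[4-(benzyloxy)phenyl]-6-Fl-2H-chromene-3-carbaldehyde | c1ccccc1COc1ccc([C@@H]2C[C@H](c3c(OCc4ccccc4)cc4c(c3OCc3ccccc3)C=C(C=O)[C@@H](c3ccc(OCc5ccccc5)cc3)O4)c3ccc(OCc4ccccc4)cc3O2)cc1 | intermediate
16 | (2R)-5,7-bis(benzyloxy)-2-[4-(benzyloxy)phenyl]-6-Fl-2H-chromen-3-yl formate | c1ccccc1COc1ccc([C@@H]2C[C@H](c3c(OCc4ccccc4)cc4c(c3OCc3ccccc3)C=C(OC=O)[C@@H](c3ccc(OCc5ccccc5)cc3)O4)c3ccc(OCc4ccccc4)cc3O2)cc1 | intermediate (not isolated)
17 | (2R)-5,7-bis(benzyloxy)-2-[4-(benzyloxy)phenyl]-6-Fl-chroman-3-one | c1ccccc1COc1ccc([C@@H]2C[C@H](c3c(OCc4ccccc4)cc4c(c3OCc3ccccc3)CC(=O)[C@@H](c3ccc(OCc5ccccc5)cc3)O4)c3ccc(OCc4ccccc4)cc3O2)cc1 | intermediate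
18 | (2R,3R)-5,7-bis(benzyloxy)-2-[4-(benzyloxy)phenyl]-6-Fl-chroman-3-ol (2,3-cis) | c1ccccc1COc1ccc([C@@H]2C[C@H](c3c(OCc4ccccc4)cc4c(c3OCc3ccccc3)C[C@@H](O)[C@@H](c3ccc(OCc5ccccc5)cc3)O4)c3ccc(OCc4ccccc4)cc3O2)cc1 | intermediate
19 | (2R,3R)-2-(4-hydroxyphenyl)-6-[(2S,4S)-7-hydroxy-2-(4-hydroxyphenyl)chroman-4-yl]chroman-3,5,7-triol | Oc1ccc([C@@H]2C[C@H](c3c(O)cc4c(c3O)C[C@@H](O)[C@@H](c3ccc(O)cc3)O4)c3ccc(O)cc3O2)cc1 | target

## Step count and least certain steps

Total step count: 11. Longest linear sequence: 9 steps (steps 1, 2, 4, 5, 6, 8, 9, 10, 11, from 1 to 19); steps 3 and 7 are side branches from 6.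

Step 8 (key step). The most likely failure is slow conjugate addition combined with erosion of facial selectivity: the phenol of 12 is hydrogen-bonded and flanked by substituents, the iminium ion of 13 is deactivated by the para oxygen, and the oxa-Michael step is reversible, so the product may form slowly and with a mixture of configurations at C-2. The fallback abandons the annulation and closes the lower pyran by epoxide–arene cyclisation; it sets out from 10 (with 6 as the source of the side chain) and comes back at 18, bypassing steps 6 to 10. Addition of CH2=CHMgBr to 6 gives (±)-1-[4-(benzyloxy)phenyl]prop-2-en-1-ol F1. Sharpless kinetic resolution (Ti(OiPr)4, L-(+)-DIPT, t-BuOOH, 4 Å MS, −20 °C) should convert its fast-reacting enantiomer into the erythro epoxy alcohol (S)-[4-(benzyloxy)phenyl][(2R)-oxiran-2-yl]methanol F2. Mitsunobu etherification of 10 with F2 (PPh3, DIAD, toluene, 0 °C) inverts the carbinol centre and gives (2S,4S)-7-(benzyloxy)-2-[4-(benzyloxy)phenyl]-4-{2,6-bis(benzyloxy)-4-[(R)-[4-(benzyloxy)phenyl][(2R)-oxiran-2-yl]methoxy]phenyl}chroman F3. Ph3PAuNTf2 in CH2Cl2 should then close the pyran by 6-endo attack of either equivalent ortho carbon of ring D on the CH2 terminus and give 18 directly.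

Step 4. The most likely failure is sluggish cycloaddition with poor enantioface discrimination, because the cation derived from 5 is stabilised by two oxygenated rings and shielded by two ortho benzyloxy groups, while the acid may oligomerise 7. The fallback builds the upper unit from a preformed flavanone and sets C-4 by ionic hydrogenation; it sets out from 2 and comes back at 9. Asymmetric conjugate addition of 4-(benzyloxy)phenylboronic acid to 7-(benzyloxy)chromen-4-one (Pd(OCOCF3)2 with the t-BuPyOx antipode that gives the 2S product) gives (2S)-7-(benzyloxy)-2-[4-(benzyloxy)phenyl]chroman-4-one F4. The aryllithium 4 made from 2, transmetalated with CeCl3 to suppress enolisation, adds at −78 °C to give (2S)-7-(benzyloxy)-2-[4-(benzyloxy)phenyl]-4-[2,6-bis(benzyloxy)-4-(triisopropylsilyloxy)phenyl]chroman-4-ol F5. Et3SiH with BF3·OEt2 at −78 °C should reduce the derived diarylmethyl cation by axial hydride delivery, which leaves both aryl groups equatorial and cis, giving 9.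

Step 9. The most likely failure is over-oxidation (epoxidation of the electron-rich enol formate or hydroxylation of ring D) or hydride migration to the acid in the peracid stage, and base-induced loss of configuration at C-2 during formate cleavage. The fallback exchanges the formyl group for oxygen through nitrogen; it sets out from 15 and comes back at 17. Pinnick oxidation (NaClO2, NaH2PO4, 2-methyl-2-butene, t-BuOH/H2O) gives (2R)-5,7-bis(benzyloxy)-2-[4-(benzyloxy)phenyl]-6-Fl-2H-chromene-3-carboxylic acid F6. Curtius rearrangement (DPPA, Et3N, t-BuOH, toluene, 80 °C) gives tert-butyl N-{(2R)-5,7-bis(benzyloxy)-2-[4-(benzyloxy)phenyl]-6-Fl-2H-chromen-3-yl}carbamate F7. Hydrolysis with aqueous oxalic acid in THF at room temperature gives 17.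

Step 2. The most likely failure is competing deprotonation at a benzylic CH2 followed by Wittig rearrangement, or slow addition of the hindered aryllithium to the phenoxide-deactivated aldehyde. The fallback reverses the polarity of the coupling; it sets out from 1 and comes back at 5. Vilsmeier formylation of 1 (POCl3, DMF; para to the hydroxyl as the main pathway, ortho isomer removed) gives 2,6-bis(benzyloxy)-4-hydroxybenzaldehyde F8. Silylation (TIPSCl, imidazole) gives 2,6-bis(benzyloxy)-4-(triisopropylsilyloxy)benzaldehyde F9. The dilithio species formed from 5-(benzyloxy)-2-bromophenol and two equivalents of n-BuLi by bromine–lithium exchange at −78 °C, where benzylic deprotonation cannot compete, adds to F9 and gives 5.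

## Further compounds

F1 | step 8 | (±)-1-[4-(benzyloxy)phenyl]prop-2-en-1-ol | C=CC(O)c1ccc(OCc2ccccc2)cc1
F2 | step 8 | (S)-[4-(benzyloxy)phenyl][(2R)-oxiran-2-yl]methanol | O[C@@H](c1ccc(OCc2ccccc2)cc1)[C@H]1CO1
F3 | step 8 | (2S,4S)-7-(benzyloxy)-2-[4-(benzyloxy)phenyl]-4-{2,6-bis(benzyloxy)-4-[(R)-[4-(benzyloxy)phenyl][(2R)-oxiran-2-yl]methoxy]phenyl}chroman | c1ccccc1COc1ccc([C@@H]2C[C@H](c3c(OCc4ccccc4)cc(O[C@H](c5ccc(OCc6ccccc6)cc5)[C@H]5CO5)cc3OCc3ccccc3)c3ccc(OCc4ccccc4)cc3O2)cc1
F4 | step 4 | (2S)-7-(benzyloxy)-2-[4-(benzyloxy)phenyl]chroman-4-one | O=C1C[C@@H](c2ccc(OCc3ccccc3)cc2)Oc2cc(OCc3ccccc3)ccc12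
F5 | step 4 | (2S)-7-(benzyloxy)-2-[4-(benzyloxy)phenyl]-4-[2,6-bis(benzyloxy)-4-(triisopropylsilyloxy)phenyl]chroman-4-ol (C-4 undefined) | OC1(c2c(OCc3ccccc3)cc(O[Si](C(C)C)(C(C)C)C(C)C)cc2OCc2ccccc2)C[C@@H](c2ccc(OCc3ccccc3)cc2)Oc2cc(OCc3ccccc3)ccc12
F6 | step 9 | (2R)-5,7-bis(benzyloxy)-2-[4-(benzyloxy)phenyl]-6-Fl-2H-chromene-3-carboxylic acid | c1ccccc1COc1ccc([C@@H]2C[C@H](c3c(OCc4ccccc4)cc4c(c3OCc3ccccc3)C=C(C(=O)O)[C@@H](c3ccc(OCc5ccccc5)cc3)O4)c3ccc(OCc4ccccc4)cc3O2)cc1
F7 | step 9 | tert-butyl N-{(2R)-5,7-bis(benzyloxy)-2-[4-(benzyloxy)phenyl]-6-Fl-2H-chromen-3-yl}carbamate | c1ccccc1COc1ccc([C@@H]2C[C@H](c3c(OCc4ccccc4)cc4c(c3OCc3ccccc3)C=C(NC(=O)OC(C)(C)C)[C@@H](c3ccc(OCc5ccccc5)cc3)O4)c3ccc(OCc4ccccc4)cc3O2)cc1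
F8 | step 2 | 2,6-bis(benzyloxy)-4-hydroxybenzaldehyde | O=Cc1c(OCc2ccccc2)cc(O)cc1OCc1ccccc1
F9 | step 2 | 2,6-bis(benzyloxy)-4-(triisopropylsilyloxy)benzaldehyde | O=Cc1c(OCc2ccccc2)cc(O[Si](C(C)C)(C(C)C)C(C)C)cc1OCc1ccccc1
A1 | alternative 1 | (3R,4R)-4-(benzyloxy)-3-[4-(benzyloxy)phenyl]-2-oxabicyclo[4.2.0]oct-1(8)-en-7-one (C-6 undefined) | O=C1C=C2O[C@H](c3ccc(OCc4ccccc4)cc3)[C@H](OCc3ccccc3)CC12
A2 | alternative 1 | (2S,4R)-7-(benzyloxy)-2-[4-(benzyloxy)phenyl]-4-[(triisopropylsilyloxy)ethynyl]chroman (2,4-cis) | c1ccccc1COc1ccc([C@@H]2C[C@H](C#CO[Si](C(C)C)(C(C)C)C(C)C)c3ccc(OCc4ccccc4)cc3O2)cc1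
A3 | alternative 1 | (2R,3R)-3-(benzyloxy)-2-[4-(benzyloxy)phenyl]-6-Fl-7-(triisopropylsilyloxy)chroman-5-ol | c1ccccc1COc1ccc([C@@H]2C[C@H](c3c(O[Si](C(C)C)(C(C)C)C(C)C)cc4c(c3O)C[C@@H](OCc3ccccc3)[C@@H](c3ccc(OCc5ccccc5)cc3)O4)c3ccc(OCc4ccccc4)cc3O2)cc1
A4 | alternative 2 | (2S,4S)-7-(benzyloxy)-2-[4-(benzyloxy)phenyl]-4-[2,6-bis(benzyloxy)-4-(triisopropylsilyloxy)phenyl]chroman (identical with 9) | c1ccccc1COc1ccc([C@@H]2C[C@H](c3c(OCc4ccccc4)cc(O[Si](C(C)C)(C(C)C)C(C)C)cc3OCc3ccccc3)c3ccc(OCc4ccccc4)cc3O2)cc1
A5 | alternative 3 | (2S,4S)-7-(benzyloxy)-2-[4-(benzyloxy)phenyl]-4-{2,6-bis(benzyloxy)-4-[(R)-[4-(benzyloxy)phenyl][(2R)-oxiran-2-yl]methoxy]phenyl}chroman (identical with F3) | c1ccccc1COc1ccc([C@@H]2C[C@H](c3c(OCc4ccccc4)cc(O[C@H](c5ccc(OCc6ccccc6)cc5)[C@H]5CO5)cc3OCc3ccccc3)c3ccc(OCc4ccccc4)cc3O2)cc1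
A6 | alternative 3 | (2R,3R)-5,7-bis(benzyloxy)-2-[4-(benzyloxy)phenyl]-6-Fl-chroman-3-ol (identical with 18) | c1ccccc1COc1ccc([C@@H]2C[C@H](c3c(OCc4ccccc4)cc4c(c3OCc3ccccc3)C[C@@H](O)[C@@H](c3ccc(OCc5ccccc5)cc3)O4)c3ccc(OCc4ccccc4)cc3O2)cc1
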